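**Plan**
1. Retrosynthetic cuts: C4–CH3 (last, from a C3–C4 silyl enol ether); H–C9/H–C11 (from C9=C11); C8–CH3; C8–C9 of ring B (aldehyde carbon onto alkyne carbon); C11–C12 (alkynyl–farnesyl); C9≡C11 from a formyl group on C10; ring A at C1–C2 and C5–C10 (Diels–Alder).
2. Forward: ring A by catalytic asymmetric Diels–Alder of a 2-silyloxydiene with methacrolein; CHO to alkyne; farnesyl bromide joined at the alkyne; ring B closed at C8–C9 by nickel-catalysed reductive alkynal cyclisation; then oxidation, methyl addition, hydrogenation and C4 methylation.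
3. Feature used: C9 bears only C8, C10 and C11, and C8 is oxygenated, so the C8–C9 bond of ring B maps onto an aldehyde carbon and an alkyne carbon held 1,2-cis on ring A. Closure leaves C8 and C9 trigonal on a cis-fused bicycle whose ring A lies under the α face of ring B.
4. Stereochemistry: C10 from the catalyst and C5 from the endo rule in one Diels–Alder event; C8 by methyl addition to the convex β face; C9 by hydroxyl-directed hydrogenation from the α face; both E alkenes are bought with farnesyl bromide.
5. The silyl enol ether serves three times: it activates the diene, masks the C3 ketone (keeping C6 pseudoaxial on ring A), and delivers the regiodefined enolate for the final C4 methylation.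

Key step: step 7

Remark: as written the target is (5S,8R,9R,10S), i.e. the A/B cis-fused decalin (H5 and CH3-10 on the same face), and the route is built for this isomer; locants are C3 ketone, C4 gem-dimethyl carbon, C5/C10 ring fusion, C8 carbinol, C9 methine, C11 and C12 the two side-chain methylenes.

Step 1
Reactants: 1 methyl 4-oxobutanoate; 2 3-(triphenyl-λ5-phosphanylidene)butan-2-one
Product: 3 methyl (4E)-5-methyl-6-oxohept-4-enoate
Conditions: toluene, 90 °C
Reagents that add atoms: none
Why: Wittig olefination of an unhindered aldehyde by an α-methyl-substituted stabilised keto ylide should give the trisubstituted enone with E geometry, which later places C6 on the outside of the diene.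

Step 2
Reactants: 3 enone ester
Product: 4 methyl (4E)-5-methyl-6-{[tri(propan-2-yl)silyl]oxy}hepta-4,6-dienoate
Conditions: i-Pr3SiOSO2CF3, Et3N, CH2Cl2, 0 °C
Reagents that add atoms: tri(propan-2-yl)silyl trifluoromethanesulfonate, CC(C)[Si](C(C)C)(C(C)C)OS(=O)(=O)C(F)(F)F
Why: Soft enolisation of the methyl ketone on its α'-methyl side (silyl triflate with a tertiary amine) should give the cross-conjugated 2-silyloxydiene, while the E alkene and the ester are not touched.

Step 3
Reactants: 4 silyloxydiene; 5 2-methylprop-2-enal (methacrolein)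
Product: 6 methyl 3-[(1R,6S)-6-formyl-2,6-dimethyl-3-{[tri(propan-2-yl)silyl]oxy}cyclohex-2-en-1-yl]propanoate
Conditions: (S)-1-(2-methylphenyl)-3,3-diphenyltetrahydro-1H,3H-pyrrolo[1,2-c][1,3,2]oxazaborole (0.2 equiv), HN(SO2CF3)2 (0.2 equiv), CH2Cl2, −78 °C
Reagents that add atoms: none
Why: Enantioselective Diels–Alder reaction under a chiral cationic oxazaborolidine, in which the 2-silyloxy and the terminal alkyl group both send the CH2 terminus of the diene to the β-carbon of methacrolein, the (S)-catalyst should leave the Re face of C2 of the formyl-bound s-trans enal open (sets quaternary C10), and the endo position of the formyl group (Alder rule, helped because the exo site next to the outside C6 chain is better filled by CH3 than by the catalyst-bound CHO) places C6 and C9 cis (sets C5).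

Step 4
Reactants: 6 aldehyde
Product: 7 methyl 3-[(1S,6S)-6-ethynyl-2,6-dimethyl-3-{[tri(propan-2-yl)silyl]oxy}cyclohex-2-en-1-yl]propanoate
Conditions: dimethyl (1-diazo-2-oxopropyl)phosphonate, K2CO3, MeOH, 0 °C to rt
Reagents that add atoms: dimethyl (1-diazo-2-oxopropyl)phosphonate, CC(=O)C(=[N+]=[N-])P(=O)(OC)OC
Why: Ohira–Bestmann (Seyferth–Gilbert) homologation of the non-enolisable aldehyde on quaternary C10 should give the terminal alkyne under carbonate conditions that spare the methyl ester and the hindered silyl enol ether; no stereocentre is touched.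

Step 5
Reactants: 7 terminal alkyne; 8 (2E,6E)-1-bromo-3,7,11-trimethyldodeca-2,6,10-triene (farnesyl bromide)
Product: 9 methyl 3-[(1S,6S)-2,6-dimethyl-6-[(4E,8E)-5,9,13-trimethyltetradeca-4,8,12-trien-1-yn-1-yl]-3-{[tri(propan-2-yl)silyl]oxy}cyclohex-2-en-1-yl]propanoate
Conditions: CuI (0.2 equiv), NaI (0.2 equiv), Cs2CO3, DMF, rt
Reagents that add atoms: none
Why: Copper-mediated coupling of a terminal alkyne with an allylic bromide (copper acetylide formed with carbonate base) should join C11 to the primary carbon C12 of the farnesyl unit and give the skipped enyne, the weak base leaving the ester alone; both E alkenes come in with 8.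

Step 6
Reactants: 9 enyne ester
Product: 10 3-[(1S,6S)-2,6-dimethyl-6-[(4E,8E)-5,9,13-trimethyltetradeca-4,8,12-trien-1-yn-1-yl]-3-{[tri(propan-2-yl)silyl]oxy}cyclohex-2-en-1-yl]propanal
Conditions: i-Bu2AlH (1.1 equiv), CH2Cl2, −78 °C; then aqueous potassium sodium tartrate
Reagents that add atoms: none
Why: Partial reduction of the methyl ester by i-Bu2AlH at low temperature should stop at the aldehyde through the stable aluminium hemiacetal; alkyne, alkenes and silyl enol ether are inert.

Step 7
Reactants: 10 alkynal
Product: 12 (1E,4aS,8aS)-5,8a-dimethyl-1-[(3E,7E)-4,8,12-trimethyltrideca-3,7,11-trien-1-ylidene]-6-{[tri(propan-2-yl)silyl]oxy}-1,2,3,4,4a,7,8,8a-octahydronaphthalen-2-ol as both C2 epimers, via diethylborinate ester 11 (not isolated)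
Conditions: Ni(cod)2 (0.1 equiv; cod = 1,5-cyclooctadiene), PBu3 (0.2 equiv), Et3B (3 equiv), toluene, rt; then H2O
Reagents that add atoms: none
Why: Zerovalent nickel ligated by PBu3 binds the alkyne and the aldehyde of 10 and couples them oxidatively, which forms the C8–C9 bond and an oxanickelacyclopentene; ethyl transfer from Et3B to nickel, β-hydride elimination (ethene) and C–H reductive elimination then place H on C11 and release the alcohol as its diethylborinate 11. The closest known reaction type is the nickel-catalysed reductive cyclisation of alkynals to cyclic allylic alcohols with an exocyclic alkene. Ring B closes in the 6-exo-dig mode (C8 onto the proximal alkyne carbon C9), and the ring fusion is cis because C6 and C9 are already cis on ring A. The only new stereocentre, the C8 carbinol, is not controlled and is erased in step 8, while the alkene geometry follows from syn addition of C8 and H across the alkyne (E, C12 cis to C10) and is immaterial because C11 ends as CH2. The step needs exo rather than seven-membered endo closure and must leave the trisubstituted alkenes and the enol ether alone; the four-atom tether, the gem-disubstitution at C10 and the inertness of isolated trisubstituted alkenes toward this oxidative cyclisation should secure both. Its value for the plan is that C8 and C9 emerge trigonal on a cis-fused bicycle, so that each can then be set from a defined face of that bicycle (steps 9 and 10).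

Step 8
Reactants: 12 allylic alcohol (C8 epimers)
Product: 13 (1E,4aS,8aS)-5,8a-dimethyl-1-[(3E,7E)-4,8,12-trimethyltrideca-3,7,11-trien-1-ylidene]-6-{[tri(propan-2-yl)silyl]oxy}-3,4,4a,7,8,8a-hexahydronaphthalen-2(1H)-one
Conditions: Dess–Martin periodinane, pyridine, CH2Cl2, 0 °C
Reagents that add atoms: none
Why: Dess–Martin oxidation of the secondary allylic alcohol under buffered conditions should converge both C8 epimers on one cross-conjugated enone without moving the skipped C13=C14 alkene into conjugation or cleaving the silyl enol ether.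

Step 9
Reactants: 13 enone
Product: 14 (1E,2R,4aS,8aS)-2,5,8a-trimethyl-1-[(3E,7E)-4,8,12-trimethyltrideca-3,7,11-trien-1-ylidene]-6-{[tri(propan-2-yl)silyl]oxy}-1,2,3,4,4a,7,8,8a-octahydronaphthalen-2-ol
Conditions: MeLi, CeCl3, THF, −78 °C; then H2O
Reagents that add atoms: methyllithium, [Li]C
Why: 1,2-Addition of a weakly basic organocerium reagent to the enone, in which allylic strain with the C4 methyl keeps C6 pseudoaxial on ring A so that C1 is axial on ring B and blocks the α face of C8, so CH3 should enter from the convex β face and the hydroxyl ends α (sets C8), while the low basicity avoids deprotonation at doubly allylic C12.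

Step 10
Reactants: 14 tertiary allylic alcohol
Product: 15 (1R,2R,4aS,8aS)-2,5,8a-trimethyl-6-{[tri(propan-2-yl)silyl]oxy}-1-[(3E,7E)-4,8,12-trimethyltrideca-3,7,11-trien-1-yl]-1,2,3,4,4a,7,8,8a-octahydronaphthalen-2-ol
Conditions: [Rh(nbd)(Ph2P(CH2)4PPh2)]BF4 (0.1 equiv; nbd = norbornadiene), H2 (60 bar), CH2Cl2, rt
Reagents that add atoms: none
Why: Hydroxyl-directed homogeneous hydrogenation with a cationic monovalent rhodium diphosphine catalyst, which binds the 8α-hydroxyl and delivers H2 to the α face of C9=C11 so that H9 ends cis to OH and the side chain β (sets C9), while the isolated trisubstituted alkenes and the tetrasubstituted enol ether cannot chelate and should not be reduced.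

Step 11
Reactants: 15 silyl enol ether
Product: 17 (4aS,5R,6R,8aS)-6-hydroxy-1,1,4a,6-tetramethyl-5-[(3E,7E)-4,8,12-trimethyltrideca-3,7,11-trien-1-yl]octahydronaphthalen-2(1H)-one, via benzyltrimethylammonium enolate 16 (not isolated)
Conditions: anhydrous PhCH2N(CH3)3F, MeI (excess), 4 Å molecular sieves, THF, 0 °C to rt
Reagents that add atoms: iodomethane, CI
Why: Fluoride cleavage of the silyl enol ether gives the regiodefined C3–C4 ammonium enolate 16, and its C-methylation at C4 (regiospecific enolate alkylation) completes the gem-dimethyl group and frees the C3 ketone in the same operation; C4 is not stereogenic and no existing stereocentre is enolisable.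

**Compound list**
1 | methyl 4-oxobutanoate | O=CCCC(=O)OC | starting material
2 | 3-(triphenyl-λ5-phosphanylidene)butan-2-one | CC(=O)C(C)=P(c1ccccc1)(c1ccccc1)c1ccccc1 | starting material
3 | methyl (4E)-5-methyl-6-oxohept-4-enoate | CC(=O)/C(C)=C/CCC(=O)OC | intermediate
4 | methyl (4E)-5-methyl-6-{[tri(propan-2-yl)silyl]oxy}hepta-4,6-dienoate | C=C(O[Si](C(C)C)(C(C)C)C(C)C)/C(C)=C/CCC(=O)OC | intermediate
5 | 2-methylprop-2-enal (methacrolein) | CC(=C)C=O | starting material
6 | methyl 3-[(1R,6S)-6-formyl-2,6-dimethyl-3-{[tri(propan-2-yl)silyl]oxy}cyclohex-2-en-1-yl]propanoate | O=C[C@@]1(C)CCC(O[Si](C(C)C)(C(C)C)C(C)C)=C(C)[C@H]1CCC(=O)OC | intermediate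
7 | methyl 3-[(1S,6S)-6-ethynyl-2,6-dimethyl-3-{[tri(propan-2-yl)silyl]oxy}cyclohex-2-en-1-yl]propanoate | C#C[C@@]1(C)CCC(O[Si](C(C)C)(C(C)C)C(C)C)=C(C)[C@H]1CCC(=O)OC | intermediate
8 | (2E,6E)-1-bromo-3,7,11-trimethyldodeca-2,6,10-triene (farnesyl bromide) | CC(C)=CCC/C(C)=C/CC/C(C)=C/CBr | starting material
9 | methyl 3-[(1S,6S)-2,6-dimethyl-6-[(4E,8E)-5,9,13-trimethyltetradeca-4,8,12-trien-1-yn-1-yl]-3-{[tri(propan-2-yl)silyl]oxy}cyclohex-2-en-1-yl]propanoate | CC(C)=CCC/C(C)=C/CC/C(C)=C/CC#C[C@@]1(C)CCC(O[Si](C(C)C)(C(C)C)C(C)C)=C(C)[C@H]1CCC(=O)OC | intermediate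
10 | 3-[(1S,6S)-2,6-dimethyl-6-[(4E,8E)-5,9,13-trimethyltetradeca-4,8,12-trien-1-yn-1-yl]-3-{[tri(propan-2-yl)silyl]oxy}cyclohex-2-en-1-yl]propanal | CC(C)=CCC/C(C)=C/CC/C(C)=C/CC#C[C@@]1(C)CCC(O[Si](C(C)C)(C(C)C)C(C)C)=C(C)[C@H]1CCC=O | intermediate
11 | O-diethylboryl ether (diethylborinate ester) of 12, both C2 epimers | CC(C)=CCC/C(C)=C/CC/C(C)=C/C/C=C1\[C@@]2(C)CCC(O[Si](C(C)C)(C(C)C)C(C)C)=C(C)[C@H]2CCC1OB(CC)CC | intermediate
12 | (1E,4aS,8aS)-5,8a-dimethyl-1-[(3E,7E)-4,8,12-trimethyltrideca-3,7,11-trien-1-ylidene]-6-{[tri(propan-2-yl)silyl]oxy}-1,2,3,4,4a,7,8,8a-octahydronaphthalen-2-ol, both C2 epimers | CC(C)=CCC/C(C)=C/CC/C(C)=C/C/C=C1\[C@@]2(C)CCC(O[Si](C(C)C)(C(C)C)C(C)C)=C(C)[C@H]2CCC1O | intermediate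
13 | (1E,4aS,8aS)-5,8a-dimethyl-1-[(3E,7E)-4,8,12-trimethyltrideca-3,7,11-trien-1-ylidene]-6-{[tri(propan-2-yl)silyl]oxy}-3,4,4a,7,8,8a-hexahydronaphthalen-2(1H)-one | CC(C)=CCC/C(C)=C/CC/C(C)=C/C/C=C1\[C@@]2(C)CCC(O[Si](C(C)C)(C(C)C)C(C)C)=C(C)[C@H]2CCC1=O | intermediate
14 | (1E,2R,4aS,8aS)-2,5,8a-trimethyl-1-[(3E,7E)-4,8,12-trimethyltrideca-3,7,11-trien-1-ylidene]-6-{[tri(propan-2-yl)silyl]oxy}-1,2,3,4,4a,7,8,8a-octahydronaphthalen-2-ol | CC(C)=CCC/C(C)=C/CC/C(C)=C/C/C=C1\[C@@]2(C)CCC(O[Si](C(C)C)(C(C)C)C(C)C)=C(C)[C@H]2CC[C@@]1(C)O | intermediate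
15 | (1R,2R,4aS,8aS)-2,5,8a-trimethyl-6-{[tri(propan-2-yl)silyl]oxy}-1-[(3E,7E)-4,8,12-trimethyltrideca-3,7,11-trien-1-yl]-1,2,3,4,4a,7,8,8a-octahydronaphthalen-2-ol | CC(C)=CCC/C(C)=C/CC/C(C)=C/CC[C@@H]1[C@@]2(C)CCC(O[Si](C(C)C)(C(C)C)C(C)C)=C(C)[C@H]2CC[C@@]1(C)O | intermediate
16 | benzyltrimethylammonium (4aS,5R,6R,8aS)-6-hydroxy-1,4a,6-trimethyl-5-[(3E,7E)-4,8,12-trimethyltrideca-3,7,11-trien-1-yl]-3,4,4a,5,6,7,8,8a-octahydronaphthalen-2-olate | CC(C)=CCC/C(C)=C/CC/C(C)=C/CC[C@@H]1[C@@]2(C)CCC([O-])=C(C)[C@H]2CC[C@@]1(C)O.C[N+](C)(C)Cc1ccccc1 | intermediate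
17 | (4aS,5R,6R,8aS)-6-hydroxy-1,1,4a,6-tetramethyl-5-[(3E,7E)-4,8,12-trimethyltrideca-3,7,11-trien-1-yl]octahydronaphthalen-2(1H)-one | CC(C)=CCC/C(C)=C/CC/C(C)=C/CC[C@@H]1[C@@]2(C)CCC(=O)C(C)(C)[C@H]2CC[C@@]1(C)O | target

**Count and risks**
Total steps: 11. Longest linear sequence: 11 steps (from 1 or 2); farnesyl bromide 8 and methacrolein 5 are bought.

Steps most likely to fail:

Step 7. Oxidative cyclisation may be slow at the alkyne carbon attached to quaternary C10, because the syn adduct presses C12 against C10. Ethyl transfer from boron or plain reduction of the aldehyde could then take over. The fallback sets out from aldehyde 10 and uses rhodium-catalysed intramolecular hydroacylation ([Rh(nbd)(Ph2P(CH2)2PPh2)]BF4 activated with H2, acetone, 60 °C). Insertion of monovalent rhodium into the formyl C–H bond, hydrometallation of the alkyne and C–C reductive elimination should give enone 13 directly, with no external reductant and without step 8. No new compound arises (entry F0), and the route is rejoined at 13.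

Step 3. The formyl group may enter exo to a significant extent, which would place C6 and C9 trans and lead into the trans-fused series, or facial discrimination may be insufficient. The fallback sets out from diene 4 and uses prop-2-enal (acrolein) with the same catalyst, for which the endo mode is more dependable. It should give methyl 3-[(1S,6S)-6-formyl-2-methyl-3-{[tri(propan-2-yl)silyl]oxy}cyclohex-2-en-1-yl]propanoate F1. Deprotonation of the aldehyde α-carbon (KOC(CH3)3, THF, −78 °C) and methylation with MeI then build quaternary C10 under substrate control. The electrophile should enter anti to the pseudoaxial C5 side chain, and the route is rejoined at 6.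

Step 11. The naked tetrasubstituted enolate may be O-methylated, or protonated by adventitious water, instead of being C-methylated at hindered C4. The fallback sets out from 15 with protodesilylation (Bu4NF, AcOH, THF, 0 °C) to (4aS,5R,6R,8aR)-6-hydroxy-1,4a,6-trimethyl-5-[(3E,7E)-4,8,12-trimethyltrideca-3,7,11-trien-1-yl]octahydronaphthalen-2(1H)-one F2 (C1 epimers). Classical methylation of its thermodynamic potassium enolate (KOC(CH3)3, (CH3)3COH, MeI) follows. In a cis-fused 3-ketone this enolate forms toward the more substituted C4, and the route arrives at 17.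

**Further compounds**
F0 | step 7 | none | none
F1 | step 3 | methyl 3-[(1S,6S)-6-formyl-2-methyl-3-{[tri(propan-2-yl)silyl]oxy}cyclohex-2-en-1-yl]propanoate | O=C[C@H]1CCC(O[Si](C(C)C)(C(C)C)C(C)C)=C(C)[C@H]1CCC(=O)OC
F2 | step 11 | (4aS,5R,6R,8aR)-6-hydroxy-1,4a,6-trimethyl-5-[(3E,7E)-4,8,12-trimethyltrideca-3,7,11-trien-1-yl]octahydronaphthalen-2(1H)-one (C1 epimers) | CC(C)=CCC/C(C)=C/CC/C(C)=C/CC[C@@H]1[C@@]2(C)CCC(=O)C(C)[C@H]2CC[C@@]1(C)O
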